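## Retrosynthetic overview

1. Isoflavan numbering is used (ring A = benzo ring; ring C = pyran ring with O1, C2, C3, C4, C4a, C8a; ring B primed). The (3R)-isoflavan is traced back through desilylation, removal of a temporary C4 oxygen and a stereo-setting transfer hydrogenation to a 2',7-dioxygenated isoflavone.
2. Key disconnection: ring C of that isoflavone is closed from an aryl 2,4-difluorobenzoate of the ring-B arylacetaldehyde by forming C3–C4 and O1–C8a in one operation (O-to-C acyl shift, then SNAr). It is the only ring formed; rings A and B are bought.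
3. Enabling feature: the free phenol oxygen O2' on ring B is ortho to C1', the carbon that carries C3, so an aroyl group parked on O2' reaches C3 through a five-membered transition state and O2' is set free again. On ring A, C4a (bearing C4) is ortho to C8a and para to C7, so a C4 carbonyl activates C8a–F for the ring closure and C7–F for later introduction of O7, and the O1/O7 donors later allow its reductive removal.
4. Ring B is dressed first: prenylation of O4', Claisen rearrangement to put the 1,1-dimethylallyl group on C5', second prenylation; the acetaldehyde arm is carried as a methyl enol ether.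
5. C3 is set after the key step by ruthenium-catalysed asymmetric transfer hydrogenation with dynamic kinetic resolution.

Key step: step 7

Remark: all methyl enol ethers in the route are carried as E/Z mixtures (written without double-bond geometry); both isomers hydrolyse to the same aldehyde.

## Route

Step 1
Reactants: 1 2,4-dihydroxybenzaldehyde; 2 1-bromo-3-methylbut-2-ene (prenyl bromide)
Product: 3 2-hydroxy-4-(prenyloxy)benzaldehyde
Conditions: K2CO3 (1 equiv), acetone, 56 °C
Reagents that add atoms: none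
Why: Williamson etherification; the 4-hydroxyl is the more acidic one and is not tied up in the hydrogen bond to the formyl group, so mono-alkylation at O4 is expected.

Step 2
Reactants: 3 2-hydroxy-4-(prenyloxy)benzaldehyde
Product: 4 2-(2-methoxyethenyl)-5-(prenyloxy)phenol (E/Z mixture)
Conditions: MeOCH2PPh3Cl (2.5 equiv), KOtBu (3.6 equiv), THF, 0 to 23 °C; aq. NH4Cl work-up, no acid
Reagents that add atoms: (methoxymethyl)triphenylphosphonium chloride, COC[P+](c1ccccc1)(c1ccccc1)c1ccccc1.[Cl-]
Why: Wittig methoxymethylenation; the non-stabilised ylide adds to the aldehyde even as its phenoxide, and the enol ether masks the arylacetaldehyde so that the ortho-phenol cannot close to a benzofuran as long as acid is avoided.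

Step 3
Reactants: 4 2-(2-methoxyethenyl)-5-(prenyloxy)phenol; 5 2,4-difluorobenzoyl chloride
Product: 6 2-(2-methoxyethenyl)-5-(prenyloxy)phenyl 2,4-difluorobenzoate
Conditions: Et3N, DMAP (cat.), CH2Cl2, 0 °C
Reagents that add atoms: none
Why: DMAP-catalysed acylation of a phenol by an acid chloride; the ester caps O2' for the Claisen step and parks the future C4 acyl group on ring B.

Step 4
Reactants: 6 2-(2-methoxyethenyl)-5-(prenyloxy)phenyl 2,4-difluorobenzoate
Product: 8 5-hydroxy-2-(2-methoxyethenyl)-4-(2-methylbut-3-en-2-yl)phenyl 2,4-difluorobenzoate, via ortho-dienone 7 (not isolated)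
Conditions: PhNEt2, 185 °C, argon
Reagents that add atoms: none
Why: Aromatic Claisen rearrangement ([3,3] shift with allyl inversion) of the aryl prenyl ether; with O2' acylated there is no chelation-driven bond fixation, so the less hindered ortho carbon (C5', para to O2') should be preferred over the carbon between the two oxygens, and tautomerisation of dienone 7 restores the phenol.

Step 5
Reactants: 8 5-hydroxy-2-(2-methoxyethenyl)-4-(2-methylbut-3-en-2-yl)phenyl 2,4-difluorobenzoate; 2 1-bromo-3-methylbut-2-ene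
Product: 9 2-(2-methoxyethenyl)-4-(2-methylbut-3-en-2-yl)-5-(prenyloxy)phenyl 2,4-difluorobenzoate
Conditions: K2CO3, acetone, 56 °C
Reagents that add atoms: none
Why: Williamson etherification of the hindered phenol under anhydrous carbonate conditions, which the aryl ester and the enol ether (no enolisable position yet) should tolerate.

Step 6
Reactants: 9 2-(2-methoxyethenyl)-4-(2-methylbut-3-en-2-yl)-5-(prenyloxy)phenyl 2,4-difluorobenzoate
Product: 10 4-(2-methylbut-3-en-2-yl)-5-(prenyloxy)-2-(2-oxoethyl)phenyl 2,4-difluorobenzoate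
Conditions: 2 M aq. HCl, THF, 23 °C; used at once
Reagents that add atoms: water, O
Why: Acid-catalysed enol ether hydrolysis (C-protonation, hydration of the oxocarbenium ion, loss of methanol) under conditions mild enough for the aryl ester and the prenyl ether.

Step 7
Reactants: 10 4-(2-methylbut-3-en-2-yl)-5-(prenyloxy)-2-(2-oxoethyl)phenyl 2,4-difluorobenzoate
Product: 12 7-fluoro-2'-hydroxy-5'-(2-methylbut-3-en-2-yl)-4'-(prenyloxy)isoflavone, via formyl ketone dianion 11 (not isolated)
Conditions: 10 added to KN(SiMe3)2 (2.2 equiv), THF, −78 to 0 °C; then DMF, 60 °C; 1 M aq. HCl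
Reagents that add atoms: none
Why: Proposed new method: deprotonation of the arylacetaldehyde gives an enolate whose C3 attacks the carbonyl of the aryl ester on O2' through a five-membered (5-exo-trig) transition state; the tetrahedral intermediate expels the O2' phenoxide (O-to-C acyl shift, C3–C4 formed), and the formyl oxygen of the resulting enolate 11 then displaces the fluoride on C8a, ortho to the new C4 carbonyl (O1–C8a formed). The closest known reactions are the Baker–Venkataraman rearrangement of ortho-acyloxy aryl ketones (the same enolate-to-ester acyl transfer, here one atom shorter and from an aldehyde enolate) and the SNAr closure of 2-fluorobenzoyl 1,3-dicarbonyl enolates to chromones. Ring C closes by a six-membered intramolecular addition–elimination at C8a (formally 6-exo-trig on the C8a=C8 bond) through a Meisenheimer adduct stabilised by the C4 carbonyl. No stereocentre is formed, C3 being trigonal in 12; it is set in step 10. The step needs C- over O-acylation of the enolate, which is secured because O-acyl transfer is reversible while C-acylation ends in the stabilised 1,3-dicarbonyl enolate. It also needs attack on the 2-fluorine and not the 4-fluorine, which is secured because only the 2-position is reached intramolecularly in a six-membered ring (the O2' phenoxide could reach it only through a seven-membered ring).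

Step 8
Reactants: 12 7-fluoro-2'-hydroxy-5'-(2-methylbut-3-en-2-yl)-4'-(prenyloxy)isoflavone
Product: 14 2',7-dihydroxy-5'-(2-methylbut-3-en-2-yl)-4'-(prenyloxy)isoflavone, via sulfonylethyl ether 13 (not isolated)
Conditions: NaH, MeSO2CH2CH2OH, DMF, 0 to 23 °C; 1 M aq. HCl
Reagents that add atoms: 2-(methylsulfonyl)ethanol, CS(=O)(=O)CCO
Why: SNAr of the fluoride para to the C4 carbonyl by the alkoxide, then base-induced β-elimination (E1cB) of methyl vinyl sulfone from ether 13, a known hydroxide-free conversion of activated aryl fluorides into phenols that spares the pyranone.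

Step 9
Reactants: 14 2',7-dihydroxy-5'-(2-methylbut-3-en-2-yl)-4'-(prenyloxy)isoflavone
Product: 15 2',7-bis(tert-butyldimethylsilyloxy)-5'-(2-methylbut-3-en-2-yl)-4'-(prenyloxy)isoflavone
Conditions: TBSCl, imidazole, DMF, 23 °C
Reagents that add atoms: tert-butyldimethylsilyl chloride, CC(C)(C)[Si](C)(C)Cl
Why: Standard silylation of both phenols; the silyl ethers keep O2' from attacking C4 in step 11 and keep O7 a neutral donor in steps 10 and 11.

Step 10
Reactants: 15 2',7-bis(tert-butyldimethylsilyloxy)-5'-(2-methylbut-3-en-2-yl)-4'-(prenyloxy)isoflavone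
Product: 17 (3R,4R)-cis-isoflavan-4-ol bis(silyl ether), via racemic isoflavanone 16 (not isolated)
Conditions: RuCl[(R,R)-TsDPEN](p-cymene) (5 mol %), HCO2H/Et3N (5:2), EtOAc, 40 °C
Reagents that add atoms: none
Why: Noyori–Ikariya asymmetric transfer hydrogenation with dynamic kinetic resolution: the ruthenium hydride first reduces C2=C3 to isoflavanone 16, whose C3 epimerises through the enol faster than the ketone is reduced, and the (R,R) catalyst is expected (usual aryl ketone model) to give the (4R) alcohol with hydride delivered anti to the C3 aryl group, so that the (3R) epimer is consumed and the cis-(3R,4R) alcohol results; the isolated alkenes are not touched by this outer-sphere hydride.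

Step 11
Reactants: 17 (3R,4R)-cis-isoflavan-4-ol bis(silyl ether)
Product: 18 (3R)-2',7-bis(tert-butyldimethylsilyloxy)-5'-(2-methylbut-3-en-2-yl)-4'-(prenyloxy)isoflavan
Conditions: Et3SiH, CF3CO2H, CH2Cl2, −40 to 0 °C
Reagents that add atoms: none
Why: Ionic hydrogenation; the C4 hydroxyl ionises readily because the cation is stabilised by O1 (ortho) and the C7 silyloxy group (para), and the silane should trap it faster than C3–H is lost, so C3 keeps its configuration.

Step 12
Reactants: 18 (3R)-2',7-bis(tert-butyldimethylsilyloxy)-5'-(2-methylbut-3-en-2-yl)-4'-(prenyloxy)isoflavan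
Product: 19 Manuifolin D
Conditions: Bu4NF, AcOH, THF, 0 °C
Reagents that add atoms: none
Why: Buffered fluoride cleavage of the two aryl silyl ethers, which should leave the prenyl ether, both alkenes and the C3 stereocentre untouched.

## Compound list

1 | 2,4-dihydroxybenzaldehyde | O=Cc1ccc(O)cc1O | starting material
2 | 1-bromo-3-methylbut-2-ene (prenyl bromide) | CC(C)=CCBr | starting material
3 | 2-hydroxy-4-[(3-methylbut-2-en-1-yl)oxy]benzaldehyde | O=Cc1ccc(OCC=C(C)C)cc1O | intermediate
4 | 2-(2-methoxyethenyl)-5-[(3-methylbut-2-en-1-yl)oxy]phenol (E/Z mixture) | COC=Cc1ccc(OCC=C(C)C)cc1O | intermediate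
5 | 2,4-difluorobenzoyl chloride | O=C(Cl)c1ccc(F)cc1F | starting material
6 | 2-(2-methoxyethenyl)-5-[(3-methylbut-2-en-1-yl)oxy]phenyl 2,4-difluorobenzoate (E/Z mixture) | COC=Cc1ccc(OCC=C(C)C)cc1OC(=O)c1ccc(F)cc1F | intermediate
7 | 6-(2-methoxyethenyl)-4-(2-methylbut-3-en-2-yl)-3-oxocyclohexa-1,5-dien-1-yl 2,4-difluorobenzoate (racemic ortho-dienone; not isolated) | COC=CC1=CC(C(C)(C)C=C)C(=O)C=C1OC(=O)c1ccc(F)cc1F | intermediate
8 | 5-hydroxy-2-(2-methoxyethenyl)-4-(2-methylbut-3-en-2-yl)phenyl 2,4-difluorobenzoate (E/Z mixture) | COC=Cc1cc(C(C)(C)C=C)c(O)cc1OC(=O)c1ccc(F)cc1F | intermediate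
9 | 2-(2-methoxyethenyl)-4-(2-methylbut-3-en-2-yl)-5-[(3-methylbut-2-en-1-yl)oxy]phenyl 2,4-difluorobenzoate (E/Z mixture) | COC=Cc1cc(C(C)(C)C=C)c(OCC=C(C)C)cc1OC(=O)c1ccc(F)cc1F | intermediate
10 | 4-(2-methylbut-3-en-2-yl)-5-[(3-methylbut-2-en-1-yl)oxy]-2-(2-oxoethyl)phenyl 2,4-difluorobenzoate | O=CCc1cc(C(C)(C)C=C)c(OCC=C(C)C)cc1OC(=O)c1ccc(F)cc1F | intermediate
11 | 3-(2,4-difluorophenyl)-2-[2-hydroxy-5-(2-methylbut-3-en-2-yl)-4-[(3-methylbut-2-en-1-yl)oxy]phenyl]-3-oxopropanal (in the flask as its dipotassium enolate phenoxide; not isolated) | O=CC(C(=O)c1ccc(F)cc1F)c1cc(C(C)(C)C=C)c(OCC=C(C)C)cc1O | intermediate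
12 | 7-fluoro-3-[2-hydroxy-5-(2-methylbut-3-en-2-yl)-4-[(3-methylbut-2-en-1-yl)oxy]phenyl]-4H-chromen-4-one | O=c1c(-c2cc(C(C)(C)C=C)c(OCC=C(C)C)cc2O)coc2cc(F)ccc12 | intermediate
13 | 3-[2-hydroxy-5-(2-methylbut-3-en-2-yl)-4-[(3-methylbut-2-en-1-yl)oxy]phenyl]-7-[2-(methylsulfonyl)ethoxy]-4H-chromen-4-one (not isolated) | O=c1c(-c2cc(C(C)(C)C=C)c(OCC=C(C)C)cc2O)coc2cc(OCCS(C)(=O)=O)ccc12 | intermediate
14 | 7-hydroxy-3-[2-hydroxy-5-(2-methylbut-3-en-2-yl)-4-[(3-methylbut-2-en-1-yl)oxy]phenyl]-4H-chromen-4-one | O=c1c(-c2cc(C(C)(C)C=C)c(OCC=C(C)C)cc2O)coc2cc(O)ccc12 | intermediate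
15 | 7-[(tert-butyldimethylsilyl)oxy]-3-[2-[(tert-butyldimethylsilyl)oxy]-5-(2-methylbut-3-en-2-yl)-4-[(3-methylbut-2-en-1-yl)oxy]phenyl]-4H-chromen-4-one | O=c1c(-c2cc(C(C)(C)C=C)c(OCC=C(C)C)cc2O[Si](C)(C)C(C)(C)C)coc2cc(O[Si](C)(C)C(C)(C)C)ccc12 | intermediate
16 | racemic 7-[(tert-butyldimethylsilyl)oxy]-3-[2-[(tert-butyldimethylsilyl)oxy]-5-(2-methylbut-3-en-2-yl)-4-[(3-methylbut-2-en-1-yl)oxy]phenyl]-2,3-dihydro-4H-chromen-4-one (not isolated) | O=C1c2ccc(O[Si](C)(C)C(C)(C)C)cc2OCC1c1cc(C(C)(C)C=C)c(OCC=C(C)C)cc1O[Si](C)(C)C(C)(C)C | intermediate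
17 | (3R,4R)-7-[(tert-butyldimethylsilyl)oxy]-3-[2-[(tert-butyldimethylsilyl)oxy]-5-(2-methylbut-3-en-2-yl)-4-[(3-methylbut-2-en-1-yl)oxy]phenyl]-3,4-dihydro-2H-chromen-4-ol (3,4-cis) | C=CC(C)(C)c1cc([C@@H]2COc3cc(O[Si](C)(C)C(C)(C)C)ccc3[C@@H]2O)c(O[Si](C)(C)C(C)(C)C)cc1OCC=C(C)C | intermediate
18 | (3R)-7-[(tert-butyldimethylsilyl)oxy]-3-[2-[(tert-butyldimethylsilyl)oxy]-5-(2-methylbut-3-en-2-yl)-4-[(3-methylbut-2-en-1-yl)oxy]phenyl]-3,4-dihydro-2H-chromene | C=CC(C)(C)c1cc([C@@H]2COc3cc(O[Si](C)(C)C(C)(C)C)ccc3C2)c(O[Si](C)(C)C(C)(C)C)cc1OCC=C(C)C | intermediate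
19 | Manuifolin D, (3R)-3-[2-hydroxy-5-(2-methylbut-3-en-2-yl)-4-[(3-methylbut-2-en-1-yl)oxy]phenyl]-3,4-dihydro-2H-chromen-7-ol | C=CC(C)(C)c1cc([C@@H]2COc3cc(O)ccc3C2)c(O)cc1OCC=C(C)C | target

## Step count and risks

Total step count: 12. Longest linear sequence: 12 steps (1 to 19); 2 and 5 are bought.

Steps most likely to fail:

1. Step 7 (proposed new method). Intermolecular aldol condensation of the aldehyde enolate may outrun the acyl shift, or the intermediate may be quenched before the SNAr closure and then cyclise through O2' onto the formyl or keto group. The fallback sets out from 9 and returns to 12, making the same two bonds intermolecularly by known enamine chemistry. Methanolysis of the aryl ester of 9 (K2CO3, MeOH) would give 2-(2-methoxyethenyl)-4-(2-methylbut-3-en-2-yl)-5-(prenyloxy)phenol F1. Silylation (TBSCl, imidazole) gives its tert-butyldimethylsilyl ether F2, and hydrolysis of the enol ether (2 M aq. HCl, THF) gives the silyl-protected arylacetaldehyde F3. Condensation with pyrrolidine (molecular sieves, toluene) gives the (E)-enamine F4, and Stork acylation with 5 (Et3N, CH2Cl2) gives the enaminone F5. Heating F5 with K2CO3 in wet DMF hydrolyses the enaminone and closes ring C by SNAr; Bu4NF then removes the silyl group to give 12.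

2. Step 4. The sigmatropic shift may be poorly regioselective between C3' and C5', and the product phenol may isomerise further on prolonged heating (abnormal Claisen pathway). The fallback sets out from 1 and returns to 9, replacing steps 1 to 5 by a cross-coupling that fixes the position. Bromination of 1 (Br2, AcOH) should give 5-bromo-2,4-dihydroxybenzaldehyde F6. Prenylation with 2 as in step 1 gives 5-bromo-2-hydroxy-4-(prenyloxy)benzaldehyde F7, Wittig methoxymethylenation as in step 2 gives 4-bromo-2-(2-methoxyethenyl)-5-(prenyloxy)phenol F8, and acylation with 5 as in step 3 gives the bromo aryl ester F9. A branch-selective Suzuki–Miyaura coupling of F9 with 4,4,5,5-tetramethyl-2-(3-methylbut-2-en-1-yl)-1,3,2-dioxaborolane (Pd(OAc)2, bulky biaryl dialkylphosphine, K3PO4, THF/H2O, 40 °C) then puts the 1,1-dimethylallyl group on the carbon that carried bromine and gives 9.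

3. Step 11. The acid may ionise the prenyl ether, and the C4 cation may lose the C3 proton, which would lead through the isoflav-3-ene to erosion of the C3 configuration. The fallback sets out from 17 and returns to 18 under neutral radical conditions (Barton–McCombie deoxygenation). 1,1'-Thiocarbonyldiimidazole (DMAP, CH2Cl2) converts the C4 hydroxyl into the O-(imidazol-1-ylthiocarbonyl) derivative F10, which is reduced without delay with Bu3SnH and AIBN in toluene at 80 °C through the benzylic C4 radical.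

## Further compounds

F1 | step 7 | 2-(2-methoxyethenyl)-4-(2-methylbut-3-en-2-yl)-5-[(3-methylbut-2-en-1-yl)oxy]phenol (E/Z mixture) | COC=Cc1cc(C(C)(C)C=C)c(OCC=C(C)C)cc1O
F2 | step 7 | tert-butyl[2-(2-methoxyethenyl)-4-(2-methylbut-3-en-2-yl)-5-[(3-methylbut-2-en-1-yl)oxy]phenoxy]dimethylsilane (E/Z mixture) | COC=Cc1cc(C(C)(C)C=C)c(OCC=C(C)C)cc1O[Si](C)(C)C(C)(C)C
F3 | step 7 | 2-[2-[(tert-butyldimethylsilyl)oxy]-5-(2-methylbut-3-en-2-yl)-4-[(3-methylbut-2-en-1-yl)oxy]phenyl]acetaldehyde | O=CCc1cc(C(C)(C)C=C)c(OCC=C(C)C)cc1O[Si](C)(C)C(C)(C)C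
F4 | step 7 | 1-[(E)-2-[2-[(tert-butyldimethylsilyl)oxy]-5-(2-methylbut-3-en-2-yl)-4-[(3-methylbut-2-en-1-yl)oxy]phenyl]ethenyl]pyrrolidine | N1(CCCC1)/C=C/c1cc(C(C)(C)C=C)c(OCC=C(C)C)cc1O[Si](C)(C)C(C)(C)C
F5 | step 7 | 2-[2-[(tert-butyldimethylsilyl)oxy]-5-(2-methylbut-3-en-2-yl)-4-[(3-methylbut-2-en-1-yl)oxy]phenyl]-1-(2,4-difluorophenyl)-3-(pyrrolidin-1-yl)prop-2-en-1-one | O=C(c1ccc(F)cc1F)C(=CN1CCCC1)c1cc(C(C)(C)C=C)c(OCC=C(C)C)cc1O[Si](C)(C)C(C)(C)C
F6 | step 4 | 5-bromo-2,4-dihydroxybenzaldehyde | O=Cc1cc(Br)c(O)cc1O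
F7 | step 4 | 5-bromo-2-hydroxy-4-[(3-methylbut-2-en-1-yl)oxy]benzaldehyde | O=Cc1cc(Br)c(OCC=C(C)C)cc1O
F8 | step 4 | 4-bromo-2-(2-methoxyethenyl)-5-[(3-methylbut-2-en-1-yl)oxy]phenol (E/Z mixture) | COC=Cc1cc(Br)c(OCC=C(C)C)cc1O
F9 | step 4 | 4-bromo-2-(2-methoxyethenyl)-5-[(3-methylbut-2-en-1-yl)oxy]phenyl 2,4-difluorobenzoate (E/Z mixture) | COC=Cc1cc(Br)c(OCC=C(C)C)cc1OC(=O)c1ccc(F)cc1F
F10 | step 11 | O-[(3R,4R)-7-[(tert-butyldimethylsilyl)oxy]-3-[2-[(tert-butyldimethylsilyl)oxy]-5-(2-methylbut-3-en-2-yl)-4-[(3-methylbut-2-en-1-yl)oxy]phenyl]-3,4-dihydro-2H-chromen-4-yl] 1H-imidazole-1-carbothioate | C=CC(C)(C)c1cc([C@@H]2COc3cc(O[Si](C)(C)C(C)(C)C)ccc3[C@@H]2OC(=S)n2ccnc2)c(O[Si](C)(C)C(C)(C)C)cc1OCC=C(C)C
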